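Start from the slowing of Monday's run, and turn the question round: what would let a slow feed of partner beat charging everything at once?

| setting | Monday's | Wednesday's | blue | green | ochre | teal |
|---|---|---|---|---|---|---|
| substrate | 10 mM | 10 mM | 10 mM (fed, over 2.5 min) | 10 mM | 10 mM | 10 mM |
| partner | 20 mM | 20 mM | 20.0 mM | 20.0 mM (fed, over 2.5 min) | 20.0 mM (in portions, 5, over 2.5 min) | 20.0 mM |
| capture agent | 0.20 mM | 0.20 mM | 0.200 mM | 0.200 mM | 0.200 mM | 0.200 mM |
| free catalyst | 0.15 mM | 0.22 mM | 0.15 mM | 0.15 mM | 0.15 mM | 0.15 mM |
| remark | run made earlier | run made earlier | all else is in the flask from the start; the feed brings no volume worth counting | all else is in the flask from the start; the feed brings no volume worth counting | first portion at the start, last at 2.5 min | everything together at the start |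
| time |  |  | 6.0 min | 6.0 min | 6.0 min | 6.0 min |

Monday's run (percent of the substrate charged): time / min: product / % = 0.200: 2; 0.500: 10; 1.00: 23; 1.50: 27; 2.00: 29; 3.00: 37; 4.00: 42

Wednesday's run (percent of the substrate charged): time / s: product / % = 10.0: 5; 15.0: 9; 25.0: 15; 40.0: 22

(scatter of a reading: 2 percentage points)

* the flask that comes out highest in amount of product, in percent of the substrate charged, or "all alike" when all lie within 1.5 percentage points (blue / green / ochre / teal / all alike)
* product at the end, in percent of the substrate charged, blue
* product at the end, in percent of the substrate charged, green
* product at the end, in percent of the substrate charged, ochre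
* product at the end, in percent of the substrate charged, teal



Monday's run makes product at 0.230 min⁻¹, counted as a fraction of the charge, over its first minute, but at 0.0650 min⁻¹ between 2.00 min and 4.00 min. Wednesday's run, with 1.47 times the catalyst, shows 1.43 times that early rate, so take rate as a gauge of working catalyst. Then at 3.00 min, with 37% made, the working share reads 28.3%. Extend that line: the ceiling, the fraction of the charge at which the rate reaches zero, reads 51.6%.

Now commit to a guess of my own: capture agent, charged at 1.33 times the catalyst, takes catalyst on a clock that ignores partner, while product follows partner. Teal repeats Monday's recipe, and 6.0 min is twice that reading's time, so square the working share: teal gives 47.5%. Blue keeps partner and capture agent as charged, so put it just under teal. In green and ochre, partner averages half its charge during the addition, so they earn at half pace while the working share falls to 34.9%. That gives each about 30.7%. To match teal with its earnings during the feed unchanged, green would need 77.1% of its catalyst working when the feed ends, against the 34.9% reckoned here.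

The forecast gave 47% for blue, 58% for green, 54% for ochre and 50% for teal, naming green: “Feeding partner would then delay exhaustion, favouring green”. The flasks give 45.0% for blue, 29.2% for green, 30.0% for ochre and 47.4% for teal, so teal comes highest.

    substrate + free catalyst ⇌ catalyst intermediate A (K = 190 M⁻¹, k = 1100 M⁻¹ s⁻¹)
    partner + catalyst intermediate A → catalyst intermediate B (k = 28.0 M⁻¹ s⁻¹)
    catalyst intermediate B → free catalyst + product (k = 5.40 s⁻¹)
    catalyst intermediate A + capture agent → trapped intermediate (k = 110 M⁻¹ s⁻¹)
    2 catalyst intermediate B ⇌ resting dimer, settled at all times (K = 16000 M⁻¹)

Partner and capture agent compete for catalyst intermediate A, and the ratio of their two steps is a selectivity factor. Strike out the step to trapped intermediate and the gap between teal and green falls from 18 percentage points to 7.7 points, so this loss is a part of the gap. Now take teal's recipe with 50 mM of partner, and scale the ceiling read from Monday's run in proportion to partner: it reads 129%, above the whole charge. That flask reaches 92.0% at 6.00 min, with 23.5% of its catalyst still free.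

(The runs were computed for substances that don't exist; the scatter is artificial.)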